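**Retrosynthetic overview** (ring labels: C1(OAc)–C2–C3=C4(Me)–C5–C6–C7(side-chain methine C1′)–C8(OAc)–C9=C10(Me), C10 bonded to C1)
1. The route rests on the Z-trisubstituted C3=C4 alkene of the ten-membered ring. It lies between the methylenes C2 and C5, away from C1, C7, C8 and C1′, so it is made last by Ramberg–Bäcklund loss of SO2 from an eleven-membered sulfone in which sulfur links C3 and C4.
2. The thiacycle (first ring) is closed by S-alkylation of a C4 thiolate with a C3 iodide and oxidised to the sulfone; the contraction then gives the ten-membered carbocycle (second and last ring event).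
3. The open chain comes from a Nozaki–Hiyama–Kishi union (C8–C9) of a keto aldehyde (C4–C8 plus side chain) with an E-alkenyl iodide (C9, C10, C1–C3, with C3 carried as chloride).
4. The keto aldehyde comes from amine-catalysed Michael addition of (R)-citronellal to methyl vinyl ketone (sets C7; C1′ from the pool). The alkenyl iodide comes from a silyl ynone by asymmetric transfer hydrogenation (sets C1) and methylalumination–iodination (sets E-C9=C10).
5. End game: removal of both silyl ethers and acetylation.

Key step: step 14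

Remark: the ring labels above are used for all intermediates. C4 is carried as both epimers from step 9 to step 13, because this centre becomes sp2 in step 14.

**Step 1**
Reactants: 1 (R)-citronellal; 2 methyl vinyl ketone
Product: 3 (2S,3R)-3,7-dimethyl-2-(3-oxobutyl)oct-6-enal
Conditions: (S)-2-[methoxy(diphenyl)methyl]pyrrolidine (10 mol%), ethyl 3,4-dihydroxybenzoate (20 mol%), neat, 4 °C
Reagents that add atoms: none
Why: Amine-catalysed (enamine) Michael addition of an aldehyde to an enone: the methoxydiphenylmethyl group of the (S)-pyrrolidine blocks one face of the E-enamine of 1, the enone should add to the open face and set C7 as (S) under catalyst control, and C1′ is carried over unchanged from 1.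

**Step 2**
Reactants: 4 bis(trimethylsilyl)acetylene; 5 3-chloropropanoyl chloride
Product: 6 5-chloro-1-(trimethylsilyl)pent-1-yn-3-one
Conditions: AlCl3, CH2Cl2, 0 °C
Reagents that add atoms: none
Why: Friedel–Crafts-type acylation with ipso-desilylation of the bis-silyl alkyne by the acyl chloride–AlCl3 complex should stop at the mono-acylated silyl ynone, which is deactivated towards a second acylation.

**Step 3**
Reactants: 6 5-chloro-1-(trimethylsilyl)pent-1-yn-3-one
Product: 7 (3S)-5-chloro-1-(trimethylsilyl)pent-1-yn-3-ol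
Conditions: Ru[(S,S)-TsDPEN](p-cymene) (1 mol%), i-PrOH, rt
Reagents that add atoms: none
Why: Noyori asymmetric transfer hydrogenation of an alkynyl ketone, in which the alkynyl group takes the place of the aryl group of the usual model so that the (S,S)-ligand should set C1 as (S); the base-free amido catalyst is used so that the β-chloro ketone does not lose HCl.

**Step 4**
Reactants: 7 (3S)-5-chloro-1-(trimethylsilyl)pent-1-yn-3-ol
Product: 8 (3S)-3-(tert-butyldimethylsilyloxy)-5-chloro-1-(trimethylsilyl)pent-1-yne
Conditions: TBSCl, imidazole, DMF, rt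
Reagents that add atoms: tert-butyldimethylsilyl chloride, CC(C)(C)[Si](C)(C)Cl
Why: Imidazole-promoted O-silylation of an unhindered secondary propargylic alcohol, which does not touch the stereocentre or the primary chloride.

**Step 5**
Reactants: 8 (3S)-3-(tert-butyldimethylsilyloxy)-5-chloro-1-(trimethylsilyl)pent-1-yne
Product: 9 (3S)-3-(tert-butyldimethylsilyloxy)-5-chloropent-1-yne
Conditions: K2CO3 (cat.), MeOH, 0 °C → rt
Reagents that add atoms: none
Why: Base-catalysed methanolysis (protodesilylation) of the C(sp)–SiMe3 bond is fast under conditions that leave the O-silyl ether and the primary chloride intact.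

**Step 6**
Reactants: 9 (3S)-3-(tert-butyldimethylsilyloxy)-5-chloropent-1-yne
Product: 11 (1E,3S)-3-(tert-butyldimethylsilyloxy)-5-chloro-1-iodo-2-methylpent-1-ene, via alkenylalane 10 (not isolated)
Conditions: Me3Al, Cp2ZrCl2 (0.3 equiv), CH2Cl2, 0 °C → rt; then I2, THF, −30 °C
Reagents that add atoms: trimethylaluminium, C[Al](C)C; iodine, II
Why: Negishi zirconium-catalysed carboalumination adds methyl and aluminium syn across the terminal alkyne with methyl on the internal carbon C10, and iodinolysis of the C–Al bond with retention should give the E-alkenyl iodide.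

**Step 7**
Reactants: 3 (2S,3R)-3,7-dimethyl-2-(3-oxobutyl)oct-6-enal; 11 (1E,3S)-3-(tert-butyldimethylsilyloxy)-5-chloro-1-iodo-2-methylpent-1-ene
Product: 13 (5S,6R,7E,9S)-9-(tert-butyldimethylsilyloxy)-11-chloro-6-hydroxy-8-methyl-5-[(2R)-6-methylhept-5-en-2-yl]undec-7-en-2-one, via alkenylchromium 12 (not isolated)
Conditions: CrCl2 (4 equiv), NiCl2 (2 mol%), DMSO, rt
Reagents that add atoms: none
Why: Nozaki–Hiyama–Kishi coupling, in which the alkenylchromium(III) species adds to the aldehyde and not to the methyl ketone or the alkyl chloride with retention of alkene geometry, and Felkin–Anh attack anti to the branched C1′ substituent of the C7 stereocentre should favour the (8R) carbinol (C6 of this name).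

**Step 8**
Reactants: 13 the C8 carbinol from step 7
Product: 14 (5S,6R,7E,9S)-6,9-bis(tert-butyldimethylsilyloxy)-11-chloro-8-methyl-5-[(2R)-6-methylhept-5-en-2-yl]undec-7-en-2-one
Conditions: TBSOTf, 2,6-lutidine, CH2Cl2, −78 °C
Reagents that add atoms: tert-butyldimethylsilyl triflate, CC(C)(C)[Si](C)(C)OS(=O)(=O)C(F)(F)F
Why: Silyl triflate O-silylation of the hindered allylic alcohol traps the open-chain hydroxy ketone, and with 2,6-lutidine at −78 °C the methyl ketone should not be turned into a silyl enol ether.

**Step 9**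
Reactants: 14 the bis-silyl ketone
Product: 15 (2RS,5S,6R,7E,9S)-6,9-bis(tert-butyldimethylsilyloxy)-11-chloro-8-methyl-5-[(2R)-6-methylhept-5-en-2-yl]undec-7-en-2-ol (both epimers at ring C4)
Conditions: NaBH4, MeOH, 0 °C
Reagents that add atoms: none
Why: Borohydride reduction of the methyl ketone spares the alkyl chloride, the silyl ethers and the alkenes, and no control at C4 is needed because both epimers converge in step 14.

**Step 10**
Reactants: 15 the C4 carbinol
Product: 16 S-[(2RS,5S,6R,7E,9S)-6,9-bis(tert-butyldimethylsilyloxy)-11-chloro-8-methyl-5-[(2R)-6-methylhept-5-en-2-yl]undec-7-en-2-yl] ethanethioate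
Conditions: PPh3, DIAD, AcSH, THF, 0 °C
Reagents that add atoms: thioacetic acid, CC(=O)S
Why: Mitsunobu thioesterification, in which thioacetate displaces the alkoxyphosphonium group at the unhindered secondary C4 by SN2 while the primary chloride is inert.

**Step 11**
Reactants: 16 the chloro thioacetate
Product: 17 S-[(2RS,5S,6R,7E,9S)-6,9-bis(tert-butyldimethylsilyloxy)-11-iodo-8-methyl-5-[(2R)-6-methylhept-5-en-2-yl]undec-7-en-2-yl] ethanethioate
Conditions: NaI, acetone, reflux
Reagents that add atoms: sodium iodide, [Na+].[I-]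
Why: Finkelstein halide exchange at the unhindered primary C3, driven by precipitation of NaCl, gives the better leaving group for the ring closure without affecting the non-nucleophilic thioacetate.

**Step 12**
Reactants: 17 the iodo thioacetate
Product: 19 (4S,5E,7R,8S)-4,7-bis(tert-butyldimethylsilyloxy)-5,11-dimethyl-8-[(2R)-6-methylhept-5-en-2-yl]thiacycloundec-5-ene (S between ring C3 and C4; both C4 epimers), via thiol 18 (not isolated)
Conditions: Cs2CO3, degassed MeOH/DMF (1:4), slow addition of 17 to 1 mM final concentration, 40 °C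
Reagents that add atoms: none
Why: Methanolysis of the thioacetate frees the caesium thiolate, which should displace the primary iodide intramolecularly (SN2 thioether macrocyclisation) under high dilution, helped by the soft nucleophile and the long C–S bonds, with oxygen excluded to avoid disulfide formation.

**Step 13**
Reactants: 19 the eleven-membered cyclic sulfide
Product: 21 (4S,5E,7R,8S)-4,7-bis(tert-butyldimethylsilyloxy)-5,11-dimethyl-8-[(2R)-6-methylhept-5-en-2-yl]thiacycloundec-5-ene 1,1-dioxide (the C3–SO2–C4 sulfone), via sulfoxide 20 (not isolated)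
Conditions: (NH4)6Mo7O24·4H2O (10 mol%), 30% aq. H2O2, EtOH, 0 °C → rt
Reagents that add atoms: hydrogen peroxide, OO
Why: Molybdate-catalysed peroxide oxidation should take the sulfide through the sulfoxide to the sulfone much faster than it epoxidises the three unactivated trisubstituted alkenes.

**Step 14**
Reactants: 21 the eleven-membered sulfone
Product: 24 (1S,3Z,7S,8R,9E)-1,8-bis(tert-butyldimethylsilyloxy)-4,10-dimethyl-7-[(2R)-6-methylhept-5-en-2-yl]cyclodeca-3,9-diene, via bromo sulfone 22 (not isolated), via episulfone 23 (not isolated)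
Conditions: KOH on Al2O3, CBr2F2, t-BuOH/CH2Cl2, 0 °C → rt
Reagents that add atoms: none
Why: Ramberg–Bäcklund rearrangement with in situ halogenation: hydroxide forms an α-sulfonyl carbanion (C3 is the more accessible, but bromination at C4 leads to the same episulfone), CBr2F2 brominates it, the second α-carbanion displaces bromide in a 1,3-elimination (3-exo-tet) to the episulfone, and cheletropic loss of SO2 leaves the C3–C4 σ and π bonds. The closest known reaction type is the contraction of medium and large cyclic sulfones to cycloalkenes under these halogenating base conditions. The ten-membered carbocycle therefore arises by contraction of the existing eleven-membered ring and not by an end-to-end C–C cyclisation. No stereocentre is formed, and C1, C7, C8 and C1′ are untouched because neither carbanion has a β-leaving group and none of these centres is acidic. The step needs Z geometry at C3=C4, which should follow from the kinetically preferred cis-fused episulfone in the hydroxide regime and from the lower strain of a cis alkene in a ten-membered ring that already holds the E-C9=C10 bond. CBr2F2 is used instead of CCl4 so that no dichlorocarbene is generated that could add to the electron-rich alkenes.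

**Step 15**
Reactants: 24 the bis-silyl diene
Product: 25 (1S,3Z,7S,8R,9E)-4,10-dimethyl-7-[(2R)-6-methylhept-5-en-2-yl]cyclodeca-3,9-diene-1,8-diol
Conditions: TBAF, THF, rt → 40 °C
Reagents that add atoms: none
Why: Fluoride-mediated desilylation cleaves both secondary allylic silyl ethers at silicon, so the carbinol configurations are retained.

**Step 16**
Reactants: 25 the diol
Product: 26 (1S,3Z,7S,8R,9E)-4,10-dimethyl-7-[(2R)-6-methylhept-5-en-2-yl]cyclodeca-3,9-diene-1,8-diyl diacetate (target)
Conditions: Ac2O, pyridine, DMAP (cat.), CH2Cl2, rt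
Reagents that add atoms: acetic anhydride, CC(=O)OC(C)=O
Why: DMAP-catalysed O-acylation of both secondary allylic alcohols proceeds at oxygen without ionisation, so configuration and alkene positions should be retained.

**Compound list**
1 | (R)-citronellal | O=CC[C@H](C)CCC=C(C)C | starting material
2 | methyl vinyl ketone | CC(=O)C=C | starting material
3 | (2S,3R)-3,7-dimethyl-2-(3-oxobutyl)oct-6-enal | CC(=O)CC[C@@H]([C@H](C)CCC=C(C)C)C=O | intermediate
4 | bis(trimethylsilyl)acetylene | C[Si](C)(C)C#C[Si](C)(C)C | starting material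
5 | 3-chloropropanoyl chloride | ClCCC(Cl)=O | starting material
6 | 5-chloro-1-(trimethylsilyl)pent-1-yn-3-one | C[Si](C)(C)C#CC(=O)CCCl | intermediate
7 | (3S)-5-chloro-1-(trimethylsilyl)pent-1-yn-3-ol | C[Si](C)(C)C#C[C@@H](O)CCCl | intermediate
8 | (3S)-3-(tert-butyldimethylsilyloxy)-5-chloro-1-(trimethylsilyl)pent-1-yne | C[Si](C)(C)C#C[C@@H](O[Si](C)(C)C(C)(C)C)CCCl | intermediate
9 | (3S)-3-(tert-butyldimethylsilyloxy)-5-chloropent-1-yne | C#C[C@@H](O[Si](C)(C)C(C)(C)C)CCCl | intermediate
10 | [(1E,3S)-3-(tert-butyldimethylsilyloxy)-5-chloro-2-methylpent-1-en-1-yl]dimethylalane (not isolated) | C[Al](C)/C=C(C)/[C@@H](O[Si](C)(C)C(C)(C)C)CCCl | intermediate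
11 | (1E,3S)-3-(tert-butyldimethylsilyloxy)-5-chloro-1-iodo-2-methylpent-1-ene | I/C=C(C)/[C@@H](O[Si](C)(C)C(C)(C)C)CCCl | intermediate
12 | [(1E,3S)-3-(tert-butyldimethylsilyloxy)-5-chloro-2-methylpent-1-en-1-yl]chromium(III) dichloride (not isolated) | Cl[Cr](Cl)/C=C(C)/[C@@H](O[Si](C)(C)C(C)(C)C)CCCl | intermediate
13 | (5S,6R,7E,9S)-9-(tert-butyldimethylsilyloxy)-11-chloro-6-hydroxy-8-methyl-5-[(2R)-6-methylhept-5-en-2-yl]undec-7-en-2-one | CC(=O)CC[C@@H]([C@H](C)CCC=C(C)C)[C@@H](O)/C=C(C)/[C@@H](O[Si](C)(C)C(C)(C)C)CCCl | intermediate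
14 | (5S,6R,7E,9S)-6,9-bis(tert-butyldimethylsilyloxy)-11-chloro-8-methyl-5-[(2R)-6-methylhept-5-en-2-yl]undec-7-en-2-one | CC(=O)CC[C@@H]([C@H](C)CCC=C(C)C)[C@@H](O[Si](C)(C)C(C)(C)C)/C=C(C)/[C@@H](O[Si](C)(C)C(C)(C)C)CCCl | intermediate
15 | (2RS,5S,6R,7E,9S)-6,9-bis(tert-butyldimethylsilyloxy)-11-chloro-8-methyl-5-[(2R)-6-methylhept-5-en-2-yl]undec-7-en-2-ol | CC(O)CC[C@@H]([C@H](C)CCC=C(C)C)[C@@H](O[Si](C)(C)C(C)(C)C)/C=C(C)/[C@@H](O[Si](C)(C)C(C)(C)C)CCCl | intermediate
16 | S-acetyl C4 thioester of the 11-chloro chain (thioacetate in place of the C4 hydroxyl of 15) | CC(SC(C)=O)CC[C@@H]([C@H](C)CCC=C(C)C)[C@@H](O[Si](C)(C)C(C)(C)C)/C=C(C)/[C@@H](O[Si](C)(C)C(C)(C)C)CCCl | intermediate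
17 | 11-iodo analogue of 16 (iodide at ring C3) | CC(SC(C)=O)CC[C@@H]([C@H](C)CCC=C(C)C)[C@@H](O[Si](C)(C)C(C)(C)C)/C=C(C)/[C@@H](O[Si](C)(C)C(C)(C)C)CCI | intermediate
18 | free C4 thiol of 17 (not isolated) | CC(S)CC[C@@H]([C@H](C)CCC=C(C)C)[C@@H](O[Si](C)(C)C(C)(C)C)/C=C(C)/[C@@H](O[Si](C)(C)C(C)(C)C)CCI | intermediate
19 | (4S,5E,7R,8S)-4,7-bis(tert-butyldimethylsilyloxy)-5,11-dimethyl-8-[(2R)-6-methylhept-5-en-2-yl]thiacycloundec-5-ene | CC(C)(C)[Si](C)(C)O[C@H]1CCSC(C)CC[C@@H]([C@H](C)CCC=C(C)C)[C@@H](O[Si](C)(C)C(C)(C)C)/C=C/1C | intermediate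
20 | S-oxide of 19 (not isolated) | CC(C)(C)[Si](C)(C)O[C@H]1CCS(=O)C(C)CC[C@@H]([C@H](C)CCC=C(C)C)[C@@H](O[Si](C)(C)C(C)(C)C)/C=C/1C | intermediate
21 | S,S-dioxide of 19 (eleven-membered C3–SO2–C4 sulfone) | CC(C)(C)[Si](C)(C)O[C@H]1CCS(=O)(=O)C(C)CC[C@@H]([C@H](C)CCC=C(C)C)[C@@H](O[Si](C)(C)C(C)(C)C)/C=C/1C | intermediate
22 | 21 carrying bromine at ring C3 (not isolated) | CC(C)(C)[Si](C)(C)O[C@H]1CC(Br)S(=O)(=O)C(C)CC[C@@H]([C@H](C)CCC=C(C)C)[C@@H](O[Si](C)(C)C(C)(C)C)/C=C/1C | intermediate
23 | cis-fused episulfone: thiirane 1,1-dioxide spanning ring C3 and C4 of the ten-membered ring (not isolated) | CC(C)(C)[Si](C)(C)O[C@H]1CC2C(C)(CC[C@@H]([C@H](C)CCC=C(C)C)[C@@H](O[Si](C)(C)C(C)(C)C)/C=C/1C)S2(=O)=O | intermediate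
24 | (1S,3Z,7S,8R,9E)-1,8-bis(tert-butyldimethylsilyloxy)-4,10-dimethyl-7-[(2R)-6-methylhept-5-en-2-yl]cyclodeca-3,9-diene | CC(C)(C)[Si](C)(C)O[C@H]1C/C=C(/C)CC[C@@H]([C@H](C)CCC=C(C)C)[C@@H](O[Si](C)(C)C(C)(C)C)/C=C/1C | intermediate
25 | (1S,3Z,7S,8R,9E)-4,10-dimethyl-7-[(2R)-6-methylhept-5-en-2-yl]cyclodeca-3,9-diene-1,8-diol | O[C@H]1C/C=C(/C)CC[C@@H]([C@H](C)CCC=C(C)C)[C@@H](O)/C=C/1C | intermediate
26 | (1S,3Z,7S,8R,9E)-4,10-dimethyl-7-[(2R)-6-methylhept-5-en-2-yl]cyclodeca-3,9-diene-1,8-diyl diacetate | CC(=O)O[C@H]1C/C=C(/C)CC[C@@H]([C@H](C)CCC=C(C)C)[C@@H](OC(C)=O)/C=C/1C | target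

**Step count and risks**
Total steps: 16. Longest linear sequence: 15 steps (steps 2–16, from 4 and 5).

Steps most likely to fail:

1. Step 14 (Ramberg–Bäcklund contraction). Halogen transfer and ring closure run in one pot, so a second bromination at C3 may outrun the 1,3-elimination, and geometric control may erode if the episulfone epimerises before SO2 is lost. The fallback is a two-stage rearrangement that sets out from 21 and comes back at 24. Sulfone 21 is deprotonated at the less hindered C3 with n-BuLi (1.05 equiv, THF, −78 °C) and quenched with hexachloroethane to give the isolated 3-chloro sulfone F1. F1 is then treated with powdered KOH in t-BuOH/CH2Cl2 at rt, where 1,3-elimination and SO2 loss should give 24 with no halogen source or carbene precursor present.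

2. Step 12 (thioether macrocyclisation). Intermolecular S-alkylation (chain growth) may compete with the slow eleven-membered closure. The fallback exchanges the two unions, with sulfur joined first between two fragments and the ring closed at C8–C9; it sets out from 3 and 11 and comes back at 19.
   - The aldehyde of 3 is masked selectively (HC(OMe)3, CeCl3·7H2O, MeOH) as the keto dimethyl acetal F2.
   - NaBH4 reduction gives the C4 carbinol F3, and Mitsunobu reaction with AcSH gives the acetal thioacetate F4.
   - 11 is converted with NaI in acetone into the iodoalkyl alkenyl iodide F5.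
   - K2CO3 in degassed MeOH joins F4 and F5 by S-alkylation at the primary iodide only, giving the open-chain sulfide acetal F6.
   - PPTS in wet acetone frees the sulfide aldehyde F7.
   - An intramolecular Nozaki–Hiyama–Kishi reaction (CrCl2, cat. NiCl2, DMSO/THF, high dilution) closes C8–C9 to the hydroxy thiacycle F8.
   - TBSOTf/2,6-lutidine then gives 19.

3. Step 7 (fragment union). Facial selectivity at the aldehyde may be insufficient, because the two α-substituents (the C1′ branch and the C6 chain) differ only moderately in size, and 3 may epimerise at C7 before addition. The fallback moves stereocontrol from the substrate to a catalyst; it sets out from 3 and 11 and comes back at 13. It is a catalytic asymmetric Ni/Cr coupling with a chiral oxazoline–sulfonamide chromium complex (cat. CrCl2, cat. NiCl2, Mn, Cp2ZrCl2, LiCl, MeCN), using the ligand antipode that reinforces the Felkin sense. No compound outside the list arises (F0).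

**Further compounds**
F1 | step 14 | 21 carrying chlorine at ring C3 (3-chloro sulfone) | CC(C)(C)[Si](C)(C)O[C@H]1CC(Cl)S(=O)(=O)C(C)CC[C@@H]([C@H](C)CCC=C(C)C)[C@@H](O[Si](C)(C)C(C)(C)C)/C=C/1C
F2 | step 12 | (5S,6R)-5-(dimethoxymethyl)-6,10-dimethylundec-9-en-2-one | CC(=O)CC[C@@H]([C@H](C)CCC=C(C)C)C(OC)OC
F3 | step 12 | (2RS,5S,6R)-5-(dimethoxymethyl)-6,10-dimethylundec-9-en-2-ol | CC(O)CC[C@@H]([C@H](C)CCC=C(C)C)C(OC)OC
F4 | step 12 | S-[(2RS,5S,6R)-5-(dimethoxymethyl)-6,10-dimethylundec-9-en-2-yl] ethanethioate | CC(SC(C)=O)CC[C@@H]([C@H](C)CCC=C(C)C)C(OC)OC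
F5 | step 12 | (1E,3S)-3-(tert-butyldimethylsilyloxy)-1,5-diiodo-2-methylpent-1-ene | I/C=C(C)/[C@@H](O[Si](C)(C)C(C)(C)C)CCI
F6 | step 12 | open-chain sulfide: C4 sulfur of F4 alkylated by C3 of F5, aldehyde as dimethyl acetal | CC(SCC[C@H](O[Si](C)(C)C(C)(C)C)/C(C)=C/I)CC[C@@H]([C@H](C)CCC=C(C)C)C(OC)OC
F7 | step 12 | open-chain sulfide aldehyde (free C8 aldehyde of F6) | CC(SCC[C@H](O[Si](C)(C)C(C)(C)C)/C(C)=C/I)CC[C@@H]([C@H](C)CCC=C(C)C)C=O
F8 | step 12 | 19 with a free hydroxyl at ring C8 (hydroxy thiacycle) | CC(C)(C)[Si](C)(C)O[C@H]1CCSC(C)CC[C@@H]([C@H](C)CCC=C(C)C)[C@@H](O)/C=C/1C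
F0 | step 7 | none | none
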